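**Plan**

- Retrosynthesis: the O6–Si bond is cut last. The two ester bonds O–C7 and O–C4 are then cut together, which turns the units BzO–C7–C1–OH and BzO–C4–C5–OH into a spiro oxirane (C1, C7) and a ring oxirane (C4, C5) on a 6-silyloxycyclohex-2-ene. Removing the ring oxirane oxygen, the silyl group and the C6 hydride leads back to the periodate dearomatisation product of salicyl alcohol.
- Enabling feature: each benzoate oxygen sits on a carbon next to a carbinol carbon (C7 beside C1; C4 beside C5, trans on the six-membered ring, with C4 allylic to C2=C3). This is the pattern left by two oxirane openings with benzoate.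
- Forward: the carbocycle is the benzene ring of salicyl alcohol and is never broken. The spiro oxirane forms in the dearomatisation; the C6 ketone is reduced; O6 is silylated; the ring oxirane is added; both oxiranes are opened by benzoate; the silyl group is removed. No C–C bond is formed.
- Stereochemistry: C1 arises racemic. An (S)-selective ketoreductase fixes C6 and turns the two enantiomers into separable diastereomers, of which the trans one is kept. The O6 silyl ether sends the epoxidising agent to the opposite face, which sets C5. Benzoate inverts C4.

Key step: step 5

**Remarks**

- Numbering: C1 is the carbinol carbon carrying C7H2, C2=C3 the alkene, C4 the ring benzoate carbon, C5 and C6 the carbinols. "Upper face" means the face of the oxygen on C1. In the target O1 and O5 are on the upper face, O4 and O6 on the lower face.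
- A racemate is written as the SMILES of its two enantiomers joined by a dot.
- Assumption: the (S)-selective ketoreductase is found by screening a commercial enzyme panel. In step 5 the primary carbon is assumed to react first; the other order would give the same product.
- The cis dienol that step 2 forms from the unwanted enantiomer of the dienone is a co-product. It is separated and discarded, is not carried forward, and therefore has no compound number.

**Route**

Step 1
Reactants: 1 salicyl alcohol (2-(hydroxymethyl)phenol)
Product: 2 racemic 1-oxaspiro[2.5]octa-5,7-dien-4-one (dienone with the C1/C7 spiro oxirane and the C6 ketone)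
Conditions: NaIO4 (1.1 equiv), H2O, 0 °C, 15 min; extraction into cold MTBE, dried over Na2SO4, used at once as a dilute solution
Reagents that add atoms: none
Why: Adler–Becker oxidation, in which periodate esterifies the phenol oxygen and the benzylic hydroxyl closes onto the ring carbon that carries it, dearomatising the ring to the 2,4-dienone with the C1/C7 oxirane in place; C1 arises racemic, and the dienone is kept cold and dilute because it dimerises by Diels–Alder reaction when concentrated.

Step 2
Reactants: 2 racemic 1-oxaspiro[2.5]octa-5,7-dien-4-one
Product: 3 (3R,4S)-1-oxaspiro[2.5]octa-5,7-dien-4-ol (trans dienol: C6–OH on the lower face, oxirane oxygen on the upper face)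
Conditions: (S)-selective ketoreductase, NADP+ (cat.), iPrOH (10 vol%), KH2PO4/K2HPO4 buffer pH 7.0, MTBE co-phase, 25 °C, slow feed of 2; chromatography on Et3N-treated SiO2
Reagents that add atoms: none
Why: Enzymatic ketone reduction with cofactor recycling by isopropanol, in which the enzyme is expected to deliver hydride to the same face of the C6 carbonyl whatever the configuration at C1, so that C6 becomes (S) throughout; the (R)-ketone should give the trans dienol 3 and the (S)-ketone the diastereomeric cis (3S,4S)-dienol, which is removed by chromatography, while slow feeding keeps the dienone too dilute to dimerise before it is reduced.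

Step 3
Reactants: 3 (3R,4S)-1-oxaspiro[2.5]octa-5,7-dien-4-ol
Product: 4 tert-butyldimethylsilyl ether of 3 (tert-butyldimethyl{[(3R,4S)-1-oxaspiro[2.5]octa-5,7-dien-4-yl]oxy}silane)
Conditions: TBSCl, imidazole, DMF, 0 °C → rt
Reagents that add atoms: tert-butyldimethylsilyl chloride (TBSCl), CC(C)(C)[Si](C)(C)Cl
Why: Silylation of a secondary alcohol with a silyl chloride and imidazole, basic conditions that spare the acid-labile vinyl oxirane and the diene; the bulky group on O6 is there to steer the next step and to block a Payne rearrangement later, and no stereocentre changes.

Step 4
Reactants: 4 tert-butyldimethylsilyl ether of 3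
Product: 5 diepoxide (cyclohex-2-ene with the C1/C7 spiro oxirane and the C4/C5 ring oxirane; both oxirane oxygens on the upper face; O6 silyl ether on the lower face)
Conditions: dimethyldioxirane (1.05 equiv, acetone solution), CH2Cl2/acetone, −20 → 0 °C
Reagents that add atoms: dimethyldioxirane (DMDO), CC1(C)OO1
Why: Electrophilic epoxidation by a neutral dioxirane (concerted oxygen transfer), in which the upper face of C4=C5 carries only the C6 hydrogen whereas its lower face is covered by the silyl ether and C2=C3 is flanked by the fully substituted C1 and its oxirane oxygen, so the oxidant should add to C4=C5 anti to the silyl ether and place the new oxirane oxygen on the upper face at C4 and C5; the acid-free reagent avoids opening either vinyl oxirane.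

Step 5
Reactants: 5 diepoxide; 6 benzoic acid
Product: 8 6-O-tert-butyldimethylsilyl kweichowenol B, via C7-monobenzoate 7 (not isolated)
Conditions: PhCO2H (6 equiv), CsO2CPh (3 equiv), DMF, 65 °C
Reagents that add atoms: benzoic acid 6, O=C(O)c1ccccc1 (net source of both benzoyloxy groups); cesium benzoate, [Cs+].[O-]C(=O)c1ccccc1 (carries the benzoate and is re-formed from 6)
Why: Benzoate attacks the oxiranes in two SN2 displacements, first at the primary C7 of the spiro oxirane (giving 7) and then at the allylic C4 of the ring oxirane, and each alkoxide set free is protonated by benzoic acid, which returns the benzoate. The closest known reactions are the carboxylate opening of 2,2-disubstituted oxiranes at their CH2 terminus and the trans opening of cyclic vinyl oxiranes at the allylic carbon. No ring is closed; two three-membered rings are opened and the O–C7 and O–C4 ester bonds are the only bonds made. The one new stereocentre, C4, is set by inversion, since benzoate enters on the face opposite the oxirane oxygen (the face of the silyl ether); the C4 benzoate therefore ends up trans to the C5 hydroxyl, while C1, C5 and C6 keep their oxygens and configurations. Site selectivity is needed at both oxiranes and comes from the substrate: C7 is primary whereas C1 is fully substituted, C4 is allylic whereas C5 is flanked by the C6 silyl ether, and SN2′ attack (at C2 for the ring oxirane, at C3 for the spiro oxirane) is not expected for an uncatalysed carboxylate, C2 being in addition next to the quaternary C1. The benzoic acid buffer keeps the medium from becoming basic enough for silyl or benzoyl migration and is too weak an acid to ionise the C1–O bond, and the silyl group on O6 excludes a Payne rearrangement.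

Step 6
Reactants: 8 6-O-tert-butyldimethylsilyl kweichowenol B
Product: 9 kweichowenol B ([(1R,4S,5S,6S)-4-(benzoyloxy)-1,5,6-trihydroxycyclohex-2-en-1-yl]methyl benzoate)
Conditions: HF·pyridine, pyridine, THF, 0 °C → rt
Reagents that add atoms: none
Why: Fluoride-mediated cleavage of the Si–O bond under buffered, non-basic conditions, chosen because basic fluoride sources promote benzoyl migration among the neighbouring oxygens; the esters, the allylic tertiary alcohol and all four stereocentres should be untouched.

**Compound list**

1 | salicyl alcohol (2-(hydroxymethyl)phenol) | OCc1ccccc1O | starting material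
2 | racemic 1-oxaspiro[2.5]octa-5,7-dien-4-one | C1O[C@]12C=CC=CC2=O.C1O[C@@]12C=CC=CC2=O | intermediate
3 | (3R,4S)-1-oxaspiro[2.5]octa-5,7-dien-4-ol (trans dienol) | C1O[C@]12C=CC=C[C@@H]2O | intermediate
4 | tert-butyldimethyl{[(3R,4S)-1-oxaspiro[2.5]octa-5,7-dien-4-yl]oxy}silane | C1O[C@]12C=CC=C[C@@H]2O[Si](C)(C)C(C)(C)C | intermediate
5 | diepoxide: C1/C7 spiro oxirane and C4/C5 ring oxirane (both oxygens on the upper face), C2=C3 alkene, O6 silyl ether on the lower face | C3O[C@]31C=C[C@H]2O[C@H]2[C@@H]1O[Si](C)(C)C(C)(C)C | intermediate
6 | benzoic acid | O=C(O)c1ccccc1 | starting material
7 | C7-monobenzoate: C1 tertiary alcohol, C4/C5 ring oxirane intact, O6 silyl ether (not isolated) | O=C(OC[C@]1(O)C=C[C@H]2O[C@H]2[C@@H]1O[Si](C)(C)C(C)(C)C)c1ccccc1 | intermediate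
8 | 6-O-tert-butyldimethylsilyl kweichowenol B | O=C(OC[C@]1(O)C=C[C@H](OC(=O)c2ccccc2)[C@@H](O)[C@@H]1O[Si](C)(C)C(C)(C)C)c1ccccc1 | intermediate
9 | kweichowenol B | O=C(OC[C@]1(O)C=C[C@H](OC(=O)c2ccccc2)[C@@H](O)[C@@H]1O)c1ccccc1 | target

**Step count**

Total: 6 steps. Longest linear sequence: 6 steps (1 → 9); benzoic acid 6 enters in step 5.

**Steps most likely to fail**

1. Step 5 (double oxirane opening). The ring oxirane may react more slowly than the spiro oxirane. Prolonged heating in the carboxylate medium could then allow silyl or benzoyl migration onto the freed O5, attack at C2 or C5, or loss of the C1–O bond. Fallback: set out from 5 and separate the two openings under two different modes of activation. CsO2CPh/PhCO2H in DMF at 40 °C would be stopped once the primary carbon has reacted, and the monobenzoate 7 isolated. With O1 now a tertiary alcohol and no longer part of an oxirane that could ionise, the remaining vinyl oxirane would be opened under acid activation by benzoic acid 6 alone (CH2Cl2 or toluene, 25–40 °C). This is a trans addition at the allylic C4 without alkoxide intermediates, and it rejoins the route at 8. The detour makes no compound that is not already numbered.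

2. Step 4 (epoxidation of the diene). The oxidant may not discriminate well enough between C4=C5 and C2=C3 or between the two faces, and traces of acid could rearomatise the diene. Fallback: set out from 2 and use hydroxyl direction for site control, followed by inversion at C6. An (R)-selective ketoreductase under the conditions of step 2 would give, from the (R)-ketone, the cis dienol (3R,4R)-1-oxaspiro[2.5]octa-5,7-dien-4-ol F1. The (S)-ketone would give the trans dienol of the mirror series, (3S,4R)-1-oxaspiro[2.5]octa-5,7-dien-4-ol F2, which is removed by chromatography. VO(acac)2 (cat.) and tBuOOH in CH2Cl2 at 0 °C epoxidise only the alkene allylic to the hydroxyl (C4=C5), on the hydroxyl face. In F1 this is also the face of the spiro oxygen, so the product should be the all-cis diepoxy alcohol F3. Mitsunobu inversion at C6 (ClCH2CO2H, PPh3, DIAD, toluene, 0 °C) would then give the chloroacetate of the C6-inverted diepoxy alcohol F4. Brief methanolysis (K2CO3 cat., MeOH, 0 °C, kept short and cold to forestall a Payne rearrangement) would free the diepoxy alcohol with O6 on the lower face F5. Immediate silylation (TBSCl, imidazole, DMF) returns to the route at 5.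

3. Step 2 (enzymatic reduction of the labile dienone). Diels–Alder dimerisation of the dienone may outrun the enzymatic reduction, or the enzyme may not keep its facial fidelity for both enantiomers. Fallback: set out from 2 and replace the enzymatic reduction by a fast chemical reduction followed by an enzymatic acylation. Luche reduction (NaBH4, CeCl3·7H2O, MeOH, −78 °C) of the cold solution of 2 consumes the dienone within minutes. It would give the racemic trans dienol F6 and the racemic cis dienol F7, which are separated by chromatography. Lipase-catalysed acylation of F6 (lipase from Burkholderia cepacia or CAL-B, vinyl acetate, MTBE, 25 °C) is expected, by the usual empirical rule for secondary alcohols, to acylate the (4R)-enantiomer to the (3S,4R)-acetate F8 and to leave the (3R,4S)-alcohol untouched. The untouched alcohol is 3, where the route is rejoined.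

**Further compounds**

F0 | step 5 | none | none
F1 | step 4 | (3R,4R)-1-oxaspiro[2.5]octa-5,7-dien-4-ol (cis dienol) | C1O[C@]12C=CC=C[C@H]2O
F2 | step 4 | (3S,4R)-1-oxaspiro[2.5]octa-5,7-dien-4-ol (trans dienol of the mirror series, removed) | C1O[C@@]12C=CC=C[C@H]2O
F3 | step 4 | all-cis diepoxy alcohol (spiro oxirane oxygen, ring oxirane and C6–OH on the upper face) | C3O[C@]31C=C[C@H]2O[C@H]2[C@H]1O
F4 | step 4 | chloroacetate of the C6-inverted diepoxy alcohol (O6 on the lower face) | C3O[C@]31C=C[C@H]2O[C@H]2[C@@H]1OC(=O)CCl
F5 | step 4 | diepoxy alcohol with C6–OH on the lower face (desilylated 5) | C3O[C@]31C=C[C@H]2O[C@H]2[C@@H]1O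
F6 | step 2 | racemic trans-1-oxaspiro[2.5]octa-5,7-dien-4-ol | C1O[C@]12C=CC=C[C@@H]2O.C1O[C@@]12C=CC=C[C@H]2O
F7 | step 2 | racemic cis-1-oxaspiro[2.5]octa-5,7-dien-4-ol (removed) | C1O[C@@]12C=CC=C[C@@H]2O.C1O[C@]12C=CC=C[C@H]2O
F8 | step 2 | (3S,4R)-1-oxaspiro[2.5]octa-5,7-dien-4-yl acetate | C1O[C@@]12C=CC=C[C@H]2OC(C)=O
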